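**Retrosynthetic overview**
1. Last C–C bond, C2′–C3′: lithiation–borylation–oxidation joins a ring-bound primary pinacol boronate with α-lithiated (R)-but-3-en-2-yl carbamate. The carbinol carbon C3′ enters as a nucleophile (reversed polarity of a ketone carbon) and takes its configuration from the reagent.
2. The boronate comes from a C1-vinyl group (hydroboration). The vinyl comes from a C1′ primary alcohol (oxidation, methylenation), freed together with the C6 hydroxyl from a trans-fused cyclic carbonate.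
3. The only carbocycle is made once, by catalytic enantioselective bromonium-triggered cyclization of an acyclic (2E,6E,9E)-trienyl tert-butyl carbonate. The carbonate closes a temporary 1,3-dioxan-2-one in the same step; this sets C1, C2, C3 and C6.
4. The trienyl carbonate comes from (2E,6E)-farnesol by carbonate formation and transposition of the terminal alkene (bromohydrin/epoxide, selenoxide elimination).

Assumption: (2E,6E)-farnesol (≥95% E,E) and (R)-but-3-en-2-ol (≥98% ee) are bought; ring atoms are called C1 (CH carrying the C5 chain), C2 (quaternary C), C3 (CHBr), C4, C5, C6 (C(CH3)OH), chain atoms C1′–C3′ count outward from C1, and acyclic compounds use farnesane numbering where stated.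

**Step 1**
Reactants: 1 (2E,6E)-farnesol
Product: 2 tert-butyl (2E,6E)-3,7,11-trimethyldodeca-2,6,10-trien-1-yl carbonate
Conditions: Boc2O (1.3 equiv), 1-methylimidazole (10 mol %), toluene, 0 °C → rt
Reagents that add atoms: di-tert-butyl dicarbonate, CC(C)(C)OC(=O)OC(=O)OC(C)(C)C
Why: Nucleophile-catalysed O-tert-butoxycarbonylation of the primary allylic alcohol; the carbonate will deactivate the 2,3-alkene toward Br+ and act as the internal oxygen nucleophile in step 4.

**Step 2**
Reactants: 2 tert-butyl (2E,6E)-farnesyl carbonate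
Product: 4 tert-butyl (2E,6E)-10,11-epoxy-3,7,11-trimethyldodeca-2,6-dien-1-yl carbonate (racemic), via bromohydrin 3 (not isolated)
Conditions: NBS (1.05 equiv), THF–H2O 4:1, 0 °C; then K2CO3, MeOH, rt
Reagents that add atoms: N-bromosuccinimide, O=C1CCC(=O)N1Br (Br of 3 only); water, O (oxygen of 3 and 4)
Why: van Tamelen-type terminal-selective bromohydrin formation (the 2,3-alkene is deactivated by the allylic carbonate and the 6,7-alkene is shielded in the coiled chain in aqueous THF) followed by intramolecular Williamson closure; the C10 stereocentre is racemic and is erased in step 3.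

**Step 3**
Reactants: 4 racemic 10,11-epoxide
Product: 7 tert-butyl (2E,6E,9E)-11-hydroxy-3,7,11-trimethyldodeca-2,6,9-trien-1-yl carbonate, via hydroxy selenide 5 (not isolated), via selenoxide 6 (not isolated)
Conditions: (PhSe)2 (0.6 equiv), NaBH4, EtOH, rt → 50 °C; then 30% H2O2, pyridine, THF, 0 °C → rt
Reagents that add atoms: diphenyl diselenide, c1ccc(cc1)[Se][Se]c1ccccc1 (PhSe of 5 and 6); hydrogen peroxide, OO (selenoxide O of 6); nothing is added to 7
Why: Sharpless–Lauer epoxide-to-allylic-alcohol transposition: the selenolate opens the epoxide at the less hindered C10 and the selenoxide eliminates syn, away from the carbinol carbon, so only the (E)-disubstituted tertiary allylic alcohol forms, with pyridine suppressing alkene epoxidation by perseleninic acid.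

**Step 4**
Reactants: 7 (2E,6E,9E)-trienyl tert-butyl carbonate
Product: 8 (4aR,5S,6S,8aS)-6-bromo-5-[(2E)-4-hydroxy-4-methylpent-2-en-1-yl]-5,8a-dimethylhexahydro-4H-1,3-benzodioxin-2-one
Conditions: NBS (1.05 equiv), chiral BINOL-derived N-triflylthiophosphoramide (10 mol %, enantiomer that delivers Br to the Si face of C6, farnesane numbering), toluene–CH2Cl2, −78 °C
Reagents that add atoms: N-bromosuccinimide, O=C1CCC(=O)N1Br
Why: Proposed new method: a chiral Lewis base carries Br+ from NBS to the Si face of C6 of the only electron-rich trisubstituted alkene (the 2,3-alkene is deactivated by the carbonate, the 9,10-alkene is disubstituted and its (E)-geometry keeps the tertiary OH away), the 2,3-alkene attacks C7 anti through a chair transition state and the carbonate C=O captures the tertiary cation anti with loss of isobutene, so the E,E geometry fixes the relative configuration of all four ring centres (equatorial Br, axial CH3 at C2 and C6, trans-fused carbonate) while the catalyst fixes the absolute one; the closest known reaction types are chiral-Lewis-base-catalysed enantioselective bromocyclization of polyprenoids and racemic BDSB-type bromonium polyene cyclizations terminated by tert-butyl carbonates.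

**Step 5**
Reactants: 8 bromo cyclic carbonate
Product: 9 (1S,2R,3S,4S)-4-bromo-2-(hydroxymethyl)-3-[(2E)-4-hydroxy-4-methylpent-2-en-1-yl]-1,3-dimethylcyclohexan-1-ol
Conditions: NaOMe (0.2 equiv), MeOH, 0 °C → rt
Reagents that add atoms: none
Why: Methoxide-catalysed transesterification (methanolysis) of the six-membered cyclic carbonate frees the primary and the tertiary hydroxyl without touching any stereocentre or the hindered secondary bromide.

**Step 6**
Reactants: 9 triol
Product: 10 (1S,2S,3S,6S)-3-bromo-6-hydroxy-2-[(2E)-4-hydroxy-4-methylpent-2-en-1-yl]-2,6-dimethylcyclohexane-1-carbaldehyde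
Conditions: TEMPO (10 mol %), PhI(OAc)2 (1.1 equiv), CH2Cl2, rt
Reagents that add atoms: none
Why: TEMPO/PhI(OAc)2 oxidation (oxoammonium catalysis) is selective for the primary alcohol over tertiary alcohols, alkenes and the bromide, and C1 already carries its substituent in the thermodynamically preferred equatorial position.

**Step 7**
Reactants: 10 hydroxy aldehyde
Product: 11 (1S,2S,3S,4S)-4-bromo-2-ethenyl-3-[(2E)-4-hydroxy-4-methylpent-2-en-1-yl]-1,3-dimethylcyclohexan-1-ol
Conditions: Ph3PCH3Br, KOtBu, THF, 0 °C; then 10, −78 → 0 °C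
Reagents that add atoms: methyltriphenylphosphonium bromide, C[P+](c1ccccc1)(c1ccccc1)c1ccccc1.[Br-]
Why: Wittig methylenation of the aldehyde; the non-stabilised ylide is too weak a base to deprotonate the tertiary alcohols, so no retro-aldol cleavage occurs and C1 keeps its configuration.

**Step 8**
Reactants: 11 vinyl diol
Product: 12 bis(trimethylsilyl) ether of 11
Conditions: N-(trimethylsilyl)imidazole (3 equiv), CH2Cl2, rt
Reagents that add atoms: N-(trimethylsilyl)imidazole, C[Si](C)(C)n1ccnc1
Why: Neutral silylation of both tertiary alcohols, so that neither an O–H proton nor a C6 alkoxide chelating the boron can interfere in step 11.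

**Step 9**
Reactants: 12 bis-silyl ether
Product: 13 2-{2-[(1S,2S,3S,6S)-3-bromo-2,6-dimethyl-2-[(2E)-4-methyl-4-(trimethylsilyloxy)pent-2-en-1-yl]-6-(trimethylsilyloxy)cyclohexyl]ethyl}-4,4,5,5-tetramethyl-1,3,2-dioxaborolane
Conditions: HBpin (1.5 equiv), [Ir(cod)Cl]2 (1.5 mol %), dppm (3 mol %), CH2Cl2, rt
Reagents that add atoms: pinacolborane, CC1(C)OBOC1(C)C
Why: Iridium-catalysed anti-Markovnikov hydroboration reacts only with the monosubstituted alkene, leaving the 1,2-disubstituted alkene, the silyl ethers and the alkyl bromide untouched, and creates no stereocentre.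

**Step 10**
Reactants: 14 (R)-but-3-en-2-ol
Product: 15 (R)-but-3-en-2-yl N,N-diisopropylcarbamate
Conditions: iPr2NCOCl, Et3N, DMAP (cat.), CH2Cl2, reflux
Reagents that add atoms: N,N-diisopropylcarbamoyl chloride, CC(C)N(C(C)C)C(Cl)=O
Why: O-Carbamoylation of the secondary allylic alcohol (Hoppe carbamate) without touching the stereocentre, which stays R.

**Step 11 (key step)**
Reactants: 13 primary pinacol boronate; 15 (R)-carbamate
Product: 20 (1S,2S,3S,4S)-4-bromo-3-[(2E)-4-hydroxy-4-methylpent-2-en-1-yl]-2-[(3S)-3-hydroxy-3-methylpent-4-en-1-yl]-1,3-dimethylcyclohexan-1-ol (target), via lithiated carbamate 16 (not isolated), via boronate complex 17 (not isolated), via tertiary boronic ester 18 (not isolated), via bis-TMS ether 19 (not isolated)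
Conditions: 15 (1.3 equiv), s-BuLi (1.25 equiv), TMEDA, Et2O, −78 °C; add 13, −78 °C → rt; NaOH, 30% H2O2, THF, 0 °C; then K2CO3, MeOH, rt
Reagents that add atoms: sec-butyllithium, [Li]C(C)CC (Li of 16 and 17 only); hydrogen peroxide, OO (the C3′ oxygen of 19 and 20)
Why: Hoppe–Aggarwal lithiation–borylation–oxidation: deprotonation gives the configurationally stable α-carbamoyloxy allyllithium 16, in which C3′ (the carbonyl carbon of methyl vinyl ketone in the conventional disconnection) is a nucleophile, this carbon is joined to the likewise nucleophilic boron-bound C2′ by borylation with retention and a 1,2-metallate shift with inversion (carbamate as leaving group), C–B oxidation with retention then turns the (R)-carbamate into the (S)-tertiary alcohol, and methanolysis removes the two trimethylsilyl groups.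

**Compound list**
1 | (2E,6E)-farnesol | OC/C=C(C)/CC/C=C(C)/CCC=C(C)C | starting material
2 | tert-butyl (2E,6E)-3,7,11-trimethyldodeca-2,6,10-trien-1-yl carbonate | CC(C)(C)OC(=O)OC/C=C(C)/CC/C=C(C)/CCC=C(C)C | intermediate
3 | tert-butyl (2E,6E)-10-bromo-11-hydroxy-3,7,11-trimethyldodeca-2,6-dien-1-yl carbonate (racemic at C10) | CC(C)(C)OC(=O)OC/C=C(C)/CC/C=C(C)/CCC(Br)C(C)(C)O | intermediate (not isolated)
4 | tert-butyl (2E,6E)-10,11-epoxy-3,7,11-trimethyldodeca-2,6-dien-1-yl carbonate (racemic) | CC(C)(C)OC(=O)OC/C=C(C)/CC/C=C(C)/CCC1OC1(C)C | intermediate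
5 | tert-butyl (2E,6E)-11-hydroxy-3,7,11-trimethyl-10-(phenylselanyl)dodeca-2,6-dien-1-yl carbonate (racemic) | CC(C)(C)OC(=O)OC/C=C(C)/CC/C=C(C)/CCC([Se]c1ccccc1)C(C)(C)O | intermediate (not isolated)
6 | selenoxide of 5 | CC(C)(C)OC(=O)OC/C=C(C)/CC/C=C(C)/CCC([Se](=O)c1ccccc1)C(C)(C)O | intermediate (not isolated)
7 | tert-butyl (2E,6E,9E)-11-hydroxy-3,7,11-trimethyldodeca-2,6,9-trien-1-yl carbonate | CC(C)(C)OC(=O)OC/C=C(C)/CC/C=C(C)/C/C=C/C(C)(C)O | intermediate
8 | (4aR,5S,6S,8aS)-6-bromo-5-[(2E)-4-hydroxy-4-methylpent-2-en-1-yl]-5,8a-dimethylhexahydro-4H-1,3-benzodioxin-2-one | O=C1OC[C@H]2[C@](C)(C/C=C/C(C)(C)O)[C@@H](Br)CC[C@]2(C)O1 | intermediate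
9 | (1S,2R,3S,4S)-4-bromo-2-(hydroxymethyl)-3-[(2E)-4-hydroxy-4-methylpent-2-en-1-yl]-1,3-dimethylcyclohexan-1-ol | OC[C@H]1[C@](C)(C/C=C/C(C)(C)O)[C@@H](Br)CC[C@]1(C)O | intermediate
10 | (1S,2S,3S,6S)-3-bromo-6-hydroxy-2-[(2E)-4-hydroxy-4-methylpent-2-en-1-yl]-2,6-dimethylcyclohexane-1-carbaldehyde | O=C[C@H]1[C@](C)(C/C=C/C(C)(C)O)[C@@H](Br)CC[C@]1(C)O | intermediate
11 | (1S,2S,3S,4S)-4-bromo-2-ethenyl-3-[(2E)-4-hydroxy-4-methylpent-2-en-1-yl]-1,3-dimethylcyclohexan-1-ol | C=C[C@H]1[C@](C)(C/C=C/C(C)(C)O)[C@@H](Br)CC[C@]1(C)O | intermediate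
12 | bis(trimethylsilyl) ether of 11 (both tertiary OH silylated) | C=C[C@H]1[C@](C)(C/C=C/C(C)(C)O[Si](C)(C)C)[C@@H](Br)CC[C@]1(C)O[Si](C)(C)C | intermediate
13 | 2-{2-[(1S,2S,3S,6S)-3-bromo-2,6-dimethyl-2-[(2E)-4-methyl-4-(trimethylsilyloxy)pent-2-en-1-yl]-6-(trimethylsilyloxy)cyclohexyl]ethyl}-4,4,5,5-tetramethyl-1,3,2-dioxaborolane | CC1(C)OB(CC[C@H]2[C@](C)(C/C=C/C(C)(C)O[Si](C)(C)C)[C@@H](Br)CC[C@]2(C)O[Si](C)(C)C)OC1(C)C | intermediate
14 | (R)-but-3-en-2-ol | C=C[C@@H](C)O | starting material
15 | (R)-but-3-en-2-yl N,N-diisopropylcarbamate | C=C[C@@H](C)OC(=O)N(C(C)C)C(C)C | intermediate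
16 | α-lithiated 15 (Li in place of H, configuration retained) | C=C[C@@]([Li])(C)OC(=O)N(C(C)C)C(C)C | intermediate (not isolated)
17 | lithium boronate (ate) complex of 16 and 13 (B in place of Li) | [Li+].C=C[C@@]([B-]1(CC[C@H]2[C@](C)(C/C=C/C(C)(C)O[Si](C)(C)C)[C@@H](Br)CC[C@]2(C)O[Si](C)(C)C)OC(C)(C)C(C)(C)O1)(C)OC(=O)N(C(C)C)C(C)C | intermediate (not isolated)
18 | tertiary allylic pinacol boronate after 1,2-shift (Bpin where the C3′ OH will stand) | C=C[C@@](C)(B1OC(C)(C)C(C)(C)O1)CC[C@H]2[C@](C)(C/C=C/C(C)(C)O[Si](C)(C)C)[C@@H](Br)CC[C@]2(C)O[Si](C)(C)C | intermediate (not isolated)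
19 | bis(trimethylsilyl) ether of 20 (ring O and pentenyl tertiary O silylated, C3′ OH free) | C=C[C@@](C)(O)CC[C@H]1[C@](C)(C/C=C/C(C)(C)O[Si](C)(C)C)[C@@H](Br)CC[C@]1(C)O[Si](C)(C)C | intermediate (not isolated)
20 | (1S,2S,3S,4S)-4-bromo-3-[(2E)-4-hydroxy-4-methylpent-2-en-1-yl]-2-[(3S)-3-hydroxy-3-methylpent-4-en-1-yl]-1,3-dimethylcyclohexan-1-ol | C=C[C@@](C)(O)CC[C@H]1[C@](C)(C/C=C/C(C)(C)O)[C@@H](Br)CC[C@]1(C)O | target

**Step count**
Total: 11 steps. Longest linear sequence: 10 (steps 1–9 and 11); step 10 is a one-step branch.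

**Three steps most likely to fail**

Step 4. Enantioselective bromonium transfer to an alkene whose two ends differ only as CH3 versus CH2R, and clean capture by the carbonate, are unproven; a moderate ee could only be raised by recrystallising 8. The fallback sets out from 7 and comes back at 8, and fixes the absolute configuration before the ring closure instead of in it. Shi asymmetric epoxidation of the electron-rich 6,7-alkene of 7 gives tert-butyl (2E,6R,7R,9E)-6,7-epoxy-11-hydroxy-3,7,11-trimethyldodeca-2,9-dien-1-yl carbonate F1. SN2 opening at the secondary carbon with Li2NiBr4 gives the anti bromohydrin tert-butyl (2E,6S,7R,9E)-6-bromo-7,11-dihydroxy-3,7,11-trimethyldodeca-2,9-dien-1-yl carbonate F2. Ionisation of its tertiary C7 hydroxyl (trifluoroacetic anhydride, then BF3·OEt2 in HFIP–CH2Cl2, −40 °C) with neighbouring-group participation of bromine regenerates the single-enantiomer bromonium ion, which cyclises as in step 4 to 8.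

Step 7. Aldehyde 10 is a β-hydroxy aldehyde flanked by two fully substituted carbons, so retro-aldol ring opening or sluggish olefination is possible. The fallback sets out from 9 and comes back at 12, and changes the protecting-group order so that no free β-hydroxy aldehyde is ever formed. N-(Trimethylsilyl)imidazole converts 9 into the tris(trimethylsilyl) ether of 9 F3. Swern oxidation, which attacks only the primary silyl ether, gives (1S,2S,3S,6S)-3-bromo-2,6-dimethyl-2-[(2E)-4-methyl-4-(trimethylsilyloxy)pent-2-en-1-yl]-6-(trimethylsilyloxy)cyclohexane-1-carbaldehyde F4. Wittig methylenation of F4 gives 12 directly, so step 8 is no longer needed.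

Step 11. The α/γ selectivity and configurational stability of the lithiated allylic carbamate, and the 1,2-shift, may fail on this substrate. The fallback sets out from 11 and comes back at 20, and builds the carbinol by asymmetric epoxidation instead. Hydroboration of 11 with 9-BBN gives the B-alkyl-9-BBN adduct of 11 F5. Suzuki–Miyaura coupling with (Z)-3-iodobut-2-en-1-ol gives (1S,2S,3S,4S)-4-bromo-2-[(3Z)-5-hydroxy-3-methylpent-3-en-1-yl]-3-[(2E)-4-hydroxy-4-methylpent-2-en-1-yl]-1,3-dimethylcyclohexan-1-ol F6. Sharpless asymmetric epoxidation with D-(−)-diethyl tartrate (the tertiary allylic alcohol is inert) gives the (2R,3S)-2,3-epoxy alcohol of F6 F7. Iodination (I2, PPh3, imidazole) gives the corresponding epoxy iodide F8. Zinc dust in ethanol opens F8 reductively to the (S)-vinyl carbinol, which is 20.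

**Further compounds**
F1 | step 4 | tert-butyl (2E,6R,7R,9E)-6,7-epoxy-11-hydroxy-3,7,11-trimethyldodeca-2,9-dien-1-yl carbonate | CC(C)(C)OC(=O)OC/C=C(C)/CC[C@H]1O[C@]1(C)C/C=C/C(C)(C)O
F2 | step 4 | tert-butyl (2E,6S,7R,9E)-6-bromo-7,11-dihydroxy-3,7,11-trimethyldodeca-2,9-dien-1-yl carbonate | CC(C)(C)OC(=O)OC/C=C(C)/CC[C@H](Br)[C@](C)(O)C/C=C/C(C)(C)O
F3 | step 7 | tris(trimethylsilyl) ether of 9 | C[Si](C)(C)OC[C@H]1[C@](C)(C/C=C/C(C)(C)O[Si](C)(C)C)[C@@H](Br)CC[C@]1(C)O[Si](C)(C)C
F4 | step 7 | (1S,2S,3S,6S)-3-bromo-2,6-dimethyl-2-[(2E)-4-methyl-4-(trimethylsilyloxy)pent-2-en-1-yl]-6-(trimethylsilyloxy)cyclohexane-1-carbaldehyde | O=C[C@H]1[C@](C)(C/C=C/C(C)(C)O[Si](C)(C)C)[C@@H](Br)CC[C@]1(C)O[Si](C)(C)C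
F5 | step 11 | B-alkyl-9-BBN adduct of 11 (boron on the terminal carbon of the former vinyl group) | C(CB3C4CCCC3CCC4)[C@H]1[C@](C)(C/C=C/C(C)(C)O)[C@@H](Br)CC[C@]1(C)O
F6 | step 11 | (1S,2S,3S,4S)-4-bromo-2-[(3Z)-5-hydroxy-3-methylpent-3-en-1-yl]-3-[(2E)-4-hydroxy-4-methylpent-2-en-1-yl]-1,3-dimethylcyclohexan-1-ol | OC/C=C(C)\CC[C@H]1[C@](C)(C/C=C/C(C)(C)O)[C@@H](Br)CC[C@]1(C)O
F7 | step 11 | (2R,3S)-2,3-epoxy alcohol of F6 (side chain 2-[(2S,3R)-3-(hydroxymethyl)-2-methyloxiran-2-yl]ethyl) | OC[C@H]1O[C@@]1(C)CC[C@H]2[C@](C)(C/C=C/C(C)(C)O)[C@@H](Br)CC[C@]2(C)O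
F8 | step 11 | epoxy iodide from F7 (CH2OH replaced by CH2I, same configuration) | IC[C@H]1O[C@@]1(C)CC[C@H]2[C@](C)(C/C=C/C(C)(C)O)[C@@H](Br)CC[C@]2(C)O
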